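Take the gamma run and keep books on the starting material, the limiting reagent. Apart from the little sitting on the catalyst, each mole stands as starting material, dormant form or target.

- gamma: starting material 0.30 M; free catalyst 1 mol%; added ligand 0.75 mM; run made earlier
- flask: starting material 0.30 M; free catalyst 1 mol%; added ligand 1.5 mM; time 25 min

gamma run (percent of the starting material charged)

| time / min | target / % | dormant form / % |
|---|---|---|
| 0.667 | 8.7 | 6.5 |
| 1.33 | 16.8 | 11.5 |
| 2.00 | 23.4 | 15.0 |
| 3.00 | 32.4 | 19.3 |
| 4.00 | 40.0 | 23.1 |
| 5.00 | 46.1 | 24.6 |

(scatter of a reading: 0.5 percentage points)

- the numbers in the tables scatter by 0.5 percentage points (one standard deviation)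
- no earlier run changes the charge of added ligand; that part of a forecast is a guess

- how much target the flask holds at 25 min, in percent of the starting material charged
- how much dormant form the flask holds at 25 min, in percent of the starting material charged

Work with what is left. At gamma's last reading, after 5.00 min, target and dormant form leave 29.3% of the starting material. Taken as a fall by the same share each minute, the fraction left in gamma falls at 0.246 min⁻¹, and with gamma's constant my reckoning books 0.216% left in the flask at 25 min. With that constant cut to half, it books 4.62%, so this entry closes small and the question is how the rest divides.

Gamma's last reading gives 34.8%. This is the dormant share, the part of what has left the starting material that stands as dormant form. At the first reading it was 42.8%, so it falls as gamma runs. No earlier run changes the added ligand, so for the flask, with twice gamma's charge, I carry the last share unchanged, as a guess. My books close at 34.7% dormant form and 65.1% target.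

The forecast differs from this reckoning: it put target at 82% (72% to 90%) and dormant form at 15.5% (9.5% to 22%), saying “The ligand effect is a guess.”

The flask gives 68.7% target and 29.5% dormant form, with 1.65% starting material left; its dormant share is 30.0%.

    catalyst intermediate B ⇌ free catalyst + target (K = 0.640 M, k = 0.848 s⁻¹)
    starting material + free catalyst → catalyst intermediate A (k = 2.09 M⁻¹ s⁻¹)
    catalyst intermediate A → catalyst intermediate B (k = 0.795 s⁻¹)
    starting material ⇌ dormant form (K = 6.00, k = 0.00158 s⁻¹)
    free catalyst + added ligand ⇌ idle complex, settled at all times (K = 595 M⁻¹)

Taken by itself, the forward step to dormant form has a half-life of 7.31 min, while the back step has one of 43.9 min, longer than the flask's 25 min. Left until 250 min, the flask holds 2.76% dormant form and 96.8% target. In the neighbour flask with 0.0060 M of added ligand, 4.4% of the charged starting material is left at 25 min, and the carried share books 33.3% of the charge as dormant form. The computed neighbour holds 43.0% dormant form and 52.6% target, a share of 45.0%, higher than the share carried from gamma's last reading.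

The readings are simulated on assumed constants; scatter was added.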